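**Retrosynthetic overview**

1. Target ⇐ desilylation, 1(10)-epoxidation, C8 methacrylation and α-methylenation of a trans-fused 6,12-lactone on a ten-membered ring that already carries the 2,3-oxirane, the C4=C15 methylene, O–C5 and O–C8.
2. Lactone ⇐ C6 ketone plus C7 enolate and BrCH2CO2Me; that enolate is the direct product of an anionic oxy-Cope ring expansion.
3. Key disconnection C8–C9 ([3,3], chair): ten-membered ring, 1(10)E olefin and C8 stereocentre ⇐ trans-1-(Z-alkoxyvinyl)-2-isopropenylcyclohexanol, whose C1–C6 bond breaks.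
4. Cyclohexanone ⇐ (S)-carvone 1 by α′-oxygenation, Luche reduction, hydroxyl-directed singlet-oxygen ene reaction with oxygen transfer, and Burgess dehydration; every centre is relayed from the carvone centre.
5. Ring order: carvone six-membered ring (bought) → 2,3-oxirane → ten-membered carbocycle → γ-lactone → 1(10)-oxirane.

Assumption and locants: the SMILES is read as (1R,2S,3S,5R,6S,7R,8S,10R)-1,10:2,3-diepoxy-5-hydroxy-8-(methacryloyloxy)germacra-4(15),11(13)-dien-12,6-olide; germacrane locants are used in the "Why" lines throughout, so carvone C1/C2/C3/C4/C5/C6 are C5/C4/C3/C2/C1/C6 (ring methyl = C15, isopropenyl = C10, C9, C14).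

**Route**

Step 1
Reactants: 1 (S)-(+)-carvone
Product: 3 (5R,6R)-2-methyl-5-(prop-1-en-2-yl)-6-[(triethylsilyl)oxy]cyclohex-2-en-1-one, via silyl dienol ether 2 (not isolated)
Conditions: LiN(iPr)2, THF, −78 °C; Et3SiCl; then mCPBA, hexane, −15 °C
Reagents that add atoms: chlorotriethylsilane, CC[Si](Cl)(CC)CC; 3-chloroperoxybenzoic acid, OOC(=O)c1cccc(Cl)c1
Why: Rubottom oxidation, in which kinetic deprotonation at C6 gives the cross-conjugated silyl dienol ether, its enol double bond is epoxidised anti to the neighbouring isopropenyl group, and 1,4-silyl migration leaves the C6 silyloxy group trans to the isopropenyl group.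

Step 2
Reactants: 3 (5R,6R)-2-methyl-5-(prop-1-en-2-yl)-6-[(triethylsilyl)oxy]cyclohex-2-en-1-one
Product: 4 (1R,5R,6R)-2-methyl-5-(prop-1-en-2-yl)-6-[(triethylsilyl)oxy]cyclohex-2-en-1-ol
Conditions: NaBH4, CeCl3·7H2O, MeOH, −78 °C
Reagents that add atoms: none
Why: Luche 1,2-reduction, with axial hydride delivery to the half-chair enone (both neighbours equatorial) giving the equatorial C5 alcohol, trans to the C6 silyloxy group and cis to the isopropenyl group.

Step 3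
Reactants: 4 (1R,5R,6R)-2-methyl-5-(prop-1-en-2-yl)-6-[(triethylsilyl)oxy]cyclohex-2-en-1-ol
Product: 6 (1R,2S,3S,4R,5S,6R)-2-methyl-5-(prop-1-en-2-yl)-4-[(triethylsilyl)oxy]-7-oxabicyclo[4.1.0]heptane-2,3-diol, via allylic hydroperoxide 5 (not isolated)
Conditions: O2, hν (Na lamp), 5,10,15,20-tetraphenylporphyrin (cat.), CH2Cl2, −20 °C; then Ti(OiPr)4 (10 mol %), 4 Å molecular sieves, −20 → 0 °C
Reagents that add atoms: dioxygen, O=O
Why: Schenck ene reaction followed by titanium-templated oxygen transfer (hydroxy-epoxidation), in which singlet oxygen adds to C4 on the face of the C5 hydroxyl and removes the pseudoaxial C2 hydrogen (the carbinol hydrogen is not abstracted), and the tertiary hydroperoxide then epoxidises the new C2=C3 bond syn to the two carbinols, so the C4, C3 and C2 oxygens all sit cis to the C5 oxygen.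

Step 4
Reactants: 6 (1R,2S,3S,4R,5S,6R)-2-methyl-5-(prop-1-en-2-yl)-4-[(triethylsilyl)oxy]-7-oxabicyclo[4.1.0]heptane-2,3-diol
Product: 7 (1R,2R,3S,4R,5S,6R)-3-[(tert-butyldimethylsilyl)oxy]-2-methyl-5-(prop-1-en-2-yl)-4-[(triethylsilyl)oxy]-7-oxabicyclo[4.1.0]heptan-2-ol
Conditions: tBuMe2SiOTf (1.1 equiv), 2,6-lutidine, CH2Cl2, −78 °C
Reagents that add atoms: tert-butyldimethylsilyl trifluoromethanesulfonate, CC(C)(C)[Si](C)(C)OS(=O)(=O)C(F)(F)F
Why: Chemoselective silyl ether formation, since the secondary C5 hydroxyl reacts far faster than the tertiary C4 hydroxyl at −78 °C and no stereocentre is touched.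

Step 5
Reactants: 7 (1R,2R,3S,4R,5S,6R)-3-[(tert-butyldimethylsilyl)oxy]-2-methyl-5-(prop-1-en-2-yl)-4-[(triethylsilyl)oxy]-7-oxabicyclo[4.1.0]heptan-2-ol
Product: 8 (1S,3R,4R,5S,6R)-3-[(tert-butyldimethylsilyl)oxy]-2-methylidene-5-(prop-1-en-2-yl)-4-[(triethylsilyl)oxy]-7-oxabicyclo[4.1.0]heptane
Conditions: Burgess reagent (MeO2CN–SO2NEt3 inner salt), benzene, 50 °C
Reagents that add atoms: none
Why: Burgess dehydration by syn elimination, where H–C5 and H–C3 are both anti to the C4–O bond so only a methyl hydrogen can be removed, giving the C4=C15 methylene exclusively.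

Step 6
Reactants: 8 (1S,3R,4R,5S,6R)-3-[(tert-butyldimethylsilyl)oxy]-2-methylidene-5-(prop-1-en-2-yl)-4-[(triethylsilyl)oxy]-7-oxabicyclo[4.1.0]heptane
Product: 10 (1S,3R,5S,6R)-3-[(tert-butyldimethylsilyl)oxy]-2-methylidene-5-(prop-1-en-2-yl)-7-oxabicyclo[4.1.0]heptan-4-one, via secondary alcohol 9 (not isolated)
Conditions: 2-iodoxybenzoic acid (IBX, 3 equiv), DMSO, 23 °C
Reagents that add atoms: none
Why: One-pot IBX desilylation and oxidation, as IBX in DMSO cleaves the triethylsilyl ether but not the tert-butyldimethylsilyl ether and oxidises the freed C6 alcohol to the ketone under neutral conditions that spare the β,γ-epoxy ketone.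

Step 7
Reactants: 11 4-methoxybenzyl alcohol; 12 ethyl vinyl ether
Product: 13 4-methoxybenzyl vinyl ether
Conditions: Hg(OAc)2 (5 mol %), ethyl vinyl ether as solvent, reflux
Reagents that add atoms: none
Why: Mercury-catalysed transfer vinylation (transetherification) driven by the excess of ethyl vinyl ether.

Step 8
Reactants: 13 4-methoxybenzyl vinyl ether
Product: 15 (Z)-1-bromo-2-[(4-methoxybenzyl)oxy]ethene, via dibromo ether 14 (not isolated)
Conditions: Br2, CH2Cl2, −78 °C; then DBU, −78 → 23 °C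
Reagents that add atoms: bromine, BrBr
Why: Bromination of the enol ether and dehydrobromination of the α-bromo ether, which gives mainly the Z bromovinyl ether (the more stable isomer, as for the ethyl analogue).

Step 9
Reactants: 10 (1S,3R,5S,6R)-3-[(tert-butyldimethylsilyl)oxy]-2-methylidene-5-(prop-1-en-2-yl)-7-oxabicyclo[4.1.0]heptan-4-one; 15 (Z)-1-bromo-2-[(4-methoxybenzyl)oxy]ethene
Product: 18 (1S,3R,4S,5S,6R)-3-[(tert-butyldimethylsilyl)oxy]-4-{(Z)-2-[(4-methoxybenzyl)oxy]ethenyl}-2-methylidene-5-(prop-1-en-2-yl)-7-oxabicyclo[4.1.0]heptan-4-ol, via vinyllithium 16 (not isolated), via vinylcerium dichloride 17 (not isolated)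
Conditions: 15, t-BuLi (2.1 equiv), Et2O, −78 °C; CeCl3, THF, −78 °C; then 10, −78 → −40 °C
Reagents that add atoms: none
Why: Bromine–lithium exchange, transmetalation and organocerium 1,2-addition, in which the weakly basic reagent attacks the C6 ketone on the face opposite the two flanking equatorial groups (C5 silyloxy, C1 isopropenyl) and the oxirane oxygen, placing the alkenyl group trans to the isopropenyl group.

Step 10
Reactants: 18 (1S,3R,4S,5S,6R)-3-[(tert-butyldimethylsilyl)oxy]-4-{(Z)-2-[(4-methoxybenzyl)oxy]ethenyl}-2-methylidene-5-(prop-1-en-2-yl)-7-oxabicyclo[4.1.0]heptan-4-ol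
Product: 21 methyl (1(10)E,2R,3S,5R,7R,8S)-5-[(tert-butyldimethylsilyl)oxy]-2,3-epoxy-8-[(4-methoxybenzyl)oxy]-6-oxo-13-norgermacra-1(10),4(15)-dien-12-oate, via potassium alkoxide 19 (not isolated), via potassium enolate 20 (not isolated)
Conditions: KH, 18-crown-6, THF, −20 → 0 °C; then BrCH2CO2Me, −78 °C
Reagents that add atoms: methyl bromoacetate, COC(=O)CBr
Why: Anionic oxy-Cope rearrangement through the chair transition state of the trans-diequatorial dialkenyl alkoxide, which breaks C1–C6 and forms C8–C9, fixes the 1(10)E olefin and transfers the ring chirality to C8 (Z enol ether gives 8S), after which the regiodefined enolate is alkylated at C7 anti to the C8 alkoxy group (7R).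

Step 11
Reactants: 21 methyl (1(10)E,2R,3S,5R,7R,8S)-5-[(tert-butyldimethylsilyl)oxy]-2,3-epoxy-8-[(4-methoxybenzyl)oxy]-6-oxo-13-norgermacra-1(10),4(15)-dien-12-oate
Product: 23 (1(10)E,2R,3S,5R,6S,7R,8S)-5-[(tert-butyldimethylsilyl)oxy]-2,3-epoxy-8-[(4-methoxybenzyl)oxy]-13-norgermacra-1(10),4(15)-dien-12,6-olide, via hydroxy ester 22 (not isolated)
Conditions: NaBH4, MeOH/THF, −40 → 0 °C
Reagents that add atoms: none
Why: Felkin–Anh hydride reduction anti to the C5 silyloxy group gives the 6S alkoxide, which closes onto the methyl ester (lactonisation) to the trans-fused γ-lactone.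

Step 12
Reactants: 23 (1(10)E,2R,3S,5R,6S,7R,8S)-5-[(tert-butyldimethylsilyl)oxy]-2,3-epoxy-8-[(4-methoxybenzyl)oxy]-13-norgermacra-1(10),4(15)-dien-12,6-olide
Product: 26 (1(10)E,2R,3S,5R,6S,7R,8S)-5-[(tert-butyldimethylsilyl)oxy]-2,3-epoxy-8-[(4-methoxybenzyl)oxy]germacra-1(10),4(15),11(13)-trien-12,6-olide, via Mannich base 24 (not isolated), via trimethylammonium iodide 25 (not isolated)
Conditions: LiN(SiMe3)2, THF, −78 °C; CH2=NMe2 I (Eschenmoser salt), −78 → 0 °C; MeI, MeOH, 23 °C; NaHCO3, CH2Cl2/H2O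
Reagents that add atoms: N,N-dimethylmethyleneiminium iodide (Eschenmoser salt), C=[N+](C)C.[I-]
Why: Eschenmoser methylenation (Mannich reaction of the lactone enolate, quaternisation, β-elimination), in which the transient C11 centre becomes sp2 and no other centre is affected.

Step 13
Reactants: 26 (1(10)E,2R,3S,5R,6S,7R,8S)-5-[(tert-butyldimethylsilyl)oxy]-2,3-epoxy-8-[(4-methoxybenzyl)oxy]germacra-1(10),4(15),11(13)-trien-12,6-olide
Product: 27 (1(10)E,2R,3S,5R,6S,7R,8S)-5-[(tert-butyldimethylsilyl)oxy]-2,3-epoxy-8-hydroxygermacra-1(10),4(15),11(13)-trien-12,6-olide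
Conditions: DDQ, CH2Cl2/pH 7 phosphate buffer, 0 °C
Reagents that add atoms: none
Why: Oxidative cleavage of the 4-methoxybenzyl ether by DDQ under buffered, neutral conditions that leave the vinyl oxirane, the silyl ether and the olefins alone.

Step 14
Reactants: 27 (1(10)E,2R,3S,5R,6S,7R,8S)-5-[(tert-butyldimethylsilyl)oxy]-2,3-epoxy-8-hydroxygermacra-1(10),4(15),11(13)-trien-12,6-olide
Product: 28 (1(10)E,2R,3S,5R,6S,7R,8S)-5-[(tert-butyldimethylsilyl)oxy]-2,3-epoxy-8-(methacryloyloxy)germacra-1(10),4(15),11(13)-trien-12,6-olide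
Conditions: methacrylic anhydride, Et3N, 4-(dimethylamino)pyridine (cat.), CH2Cl2, 0 → 23 °C
Reagents that add atoms: methacrylic anhydride, C=C(C)C(=O)OC(=O)C(C)=C
Why: Nucleophile-catalysed acylation of the only free hydroxyl, with retention at C8.

Step 15
Reactants: 28 (1(10)E,2R,3S,5R,6S,7R,8S)-5-[(tert-butyldimethylsilyl)oxy]-2,3-epoxy-8-(methacryloyloxy)germacra-1(10),4(15),11(13)-trien-12,6-olide
Product: 29 (1R,2S,3S,5R,6S,7R,8S,10R)-5-[(tert-butyldimethylsilyl)oxy]-1,10:2,3-diepoxy-8-(methacryloyloxy)germacra-4(15),11(13)-dien-12,6-olide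
Conditions: dimethyldioxirane, acetone/CH2Cl2, −20 °C
Reagents that add atoms: dimethyldioxirane, CC1(C)OO1
Why: Electrophilic epoxidation by the dioxirane, selective for the trisubstituted 1(10)E olefin over the hindered C4 methylene (flanked by the oxirane and the silyloxy group) and the two acrylates, with attack on the outer face of the trans-lactone-fused ring as in the peracid epoxidation of related 1(10)E-germacranolides, giving the 1R,10R trans-oxirane.

Step 16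
Reactants: 29 (1R,2S,3S,5R,6S,7R,8S,10R)-5-[(tert-butyldimethylsilyl)oxy]-1,10:2,3-diepoxy-8-(methacryloyloxy)germacra-4(15),11(13)-dien-12,6-olide
Product: 30 (1R,2S,3S,5R,6S,7R,8S,10R)-1,10:2,3-diepoxy-5-hydroxy-8-(methacryloyloxy)germacra-4(15),11(13)-dien-12,6-olide
Conditions: Bu4NF, AcOH, THF, 0 → 23 °C
Reagents that add atoms: none
Why: Fluoride desilylation buffered with acetic acid, which frees the C5 hydroxyl without opening either oxirane or adding to the acrylates.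

**Compound list**

1 | (S)-(+)-carvone, (5S)-2-methyl-5-(prop-1-en-2-yl)cyclohex-2-en-1-one | CC1=CC[C@H](C(C)=C)CC1=O | starting material
2 | (S)-triethyl{[6-methyl-3-(prop-1-en-2-yl)cyclohexa-1,5-dien-1-yl]oxy}silane | CC1=CC[C@H](C(C)=C)C=C1O[Si](CC)(CC)CC | intermediate (not isolated)
3 | (5R,6R)-2-methyl-5-(prop-1-en-2-yl)-6-[(triethylsilyl)oxy]cyclohex-2-en-1-one (silyloxy trans to isopropenyl) | CC1=CC[C@H](C(C)=C)[C@@H](O[Si](CC)(CC)CC)C1=O | intermediate
4 | (1R,5R,6R)-2-methyl-5-(prop-1-en-2-yl)-6-[(triethylsilyl)oxy]cyclohex-2-en-1-ol | CC1=CC[C@H](C(C)=C)[C@@H](O[Si](CC)(CC)CC)[C@@H]1O | intermediate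
5 | (1S,2R,5R,6R)-2-hydroperoxy-2-methyl-5-(prop-1-en-2-yl)-6-[(triethylsilyl)oxy]cyclohex-3-en-1-ol | C[C@@]1(OO)C=C[C@H](C(C)=C)[C@@H](O[Si](CC)(CC)CC)[C@@H]1O | intermediate (not isolated)
6 | (1R,2S,3S,4R,5S,6R)-2-methyl-5-(prop-1-en-2-yl)-4-[(triethylsilyl)oxy]-7-oxabicyclo[4.1.0]heptane-2,3-diol | C[C@@]1(O)[C@@H]2O[C@@H]2[C@H](C(C)=C)[C@@H](O[Si](CC)(CC)CC)[C@@H]1O | intermediate
7 | (1R,2R,3S,4R,5S,6R)-3-[(tert-butyldimethylsilyl)oxy]-2-methyl-5-(prop-1-en-2-yl)-4-[(triethylsilyl)oxy]-7-oxabicyclo[4.1.0]heptan-2-ol | C[C@@]1(O)[C@@H]2O[C@@H]2[C@H](C(C)=C)[C@@H](O[Si](CC)(CC)CC)[C@@H]1O[Si](C)(C)C(C)(C)C | intermediate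
8 | (1S,3R,4R,5S,6R)-3-[(tert-butyldimethylsilyl)oxy]-2-methylidene-5-(prop-1-en-2-yl)-4-[(triethylsilyl)oxy]-7-oxabicyclo[4.1.0]heptane | C=C1[C@@H]2O[C@@H]2[C@H](C(C)=C)[C@@H](O[Si](CC)(CC)CC)[C@@H]1O[Si](C)(C)C(C)(C)C | intermediate
9 | (1S,3R,4R,5R,6R)-3-[(tert-butyldimethylsilyl)oxy]-2-methylidene-5-(prop-1-en-2-yl)-7-oxabicyclo[4.1.0]heptan-4-ol | C=C1[C@@H]2O[C@@H]2[C@H](C(C)=C)[C@@H](O)[C@@H]1O[Si](C)(C)C(C)(C)C | intermediate (not isolated)
10 | (1S,3R,5S,6R)-3-[(tert-butyldimethylsilyl)oxy]-2-methylidene-5-(prop-1-en-2-yl)-7-oxabicyclo[4.1.0]heptan-4-one | C=C1[C@@H]2O[C@@H]2[C@H](C(C)=C)C(=O)[C@@H]1O[Si](C)(C)C(C)(C)C | intermediate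
11 | 4-methoxybenzyl alcohol | COc1ccc(CO)cc1 | starting material
12 | ethyl vinyl ether | C=COCC | starting material
13 | 4-methoxybenzyl vinyl ether | C=COCc1ccc(OC)cc1 | intermediate
14 | 1-[(1,2-dibromoethoxy)methyl]-4-methoxybenzene | BrCC(Br)OCc1ccc(OC)cc1 | intermediate (not isolated)
15 | (Z)-1-bromo-2-[(4-methoxybenzyl)oxy]ethene | Br/C=C\OCc1ccc(OC)cc1 | intermediate
16 | (Z)-{2-[(4-methoxybenzyl)oxy]ethenyl}lithium | [Li]/C=C\OCc1ccc(OC)cc1 | intermediate (not isolated)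
17 | dichloro{(Z)-2-[(4-methoxybenzyl)oxy]ethenyl}cerium | Cl[Ce](Cl)/C=C\OCc1ccc(OC)cc1 | intermediate (not isolated)
18 | (1S,3R,4S,5S,6R)-3-[(tert-butyldimethylsilyl)oxy]-4-{(Z)-2-[(4-methoxybenzyl)oxy]ethenyl}-2-methylidene-5-(prop-1-en-2-yl)-7-oxabicyclo[4.1.0]heptan-4-ol (alkenyl trans to isopropenyl) | C=C1[C@@H]2O[C@@H]2[C@H](C(C)=C)[C@@](O)(/C=C\OCc3ccc(OC)cc3)[C@@H]1O[Si](C)(C)C(C)(C)C | intermediate
19 | potassium alkoxide of 18 | C=C1[C@@H]2O[C@@H]2[C@H](C(C)=C)[C@@]([O-])(/C=C\OCc3ccc(OC)cc3)[C@@H]1O[Si](C)(C)C(C)(C)C.[K+] | intermediate (not isolated)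
20 | potassium C6(O)=C7 enolate of the ring-expanded ketone (1(10)E, 2,3-epoxide, 4(15)-ene, 5-silyloxy, 8S-PMB ether) | COc1ccc(CO[C@H]2C/C(C)=C/[C@H]3O[C@H]3C(=C)[C@@H](O[Si](C)(C)C(C)(C)C)C([O-])=C2)cc1.[K+] | intermediate (not isolated)
21 | methyl (1(10)E,2R,3S,5R,7R,8S)-5-[(tert-butyldimethylsilyl)oxy]-2,3-epoxy-8-[(4-methoxybenzyl)oxy]-6-oxo-13-norgermacra-1(10),4(15)-dien-12-oate | COc1ccc(CO[C@H]2C/C(C)=C/[C@H]3O[C@H]3C(=C)[C@@H](O[Si](C)(C)C(C)(C)C)C(=O)[C@@H]2CC(=O)OC)cc1 | intermediate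
22 | methyl (1(10)E,2R,3S,5R,6S,7S,8S)-5-[(tert-butyldimethylsilyl)oxy]-2,3-epoxy-6-hydroxy-8-[(4-methoxybenzyl)oxy]-13-norgermacra-1(10),4(15)-dien-12-oate | COc1ccc(CO[C@H]2C/C(C)=C/[C@H]3O[C@H]3C(=C)[C@@H](O[Si](C)(C)C(C)(C)C)[C@@H](O)[C@@H]2CC(=O)OC)cc1 | intermediate (not isolated)
23 | (1(10)E,2R,3S,5R,6S,7R,8S)-5-[(tert-butyldimethylsilyl)oxy]-2,3-epoxy-8-[(4-methoxybenzyl)oxy]-13-norgermacra-1(10),4(15)-dien-12,6-olide (trans-fused lactone) | COc1ccc(CO[C@H]2C/C(C)=C/[C@H]3O[C@H]3C(=C)[C@@H](O[Si](C)(C)C(C)(C)C)[C@H]3OC(=O)C[C@@H]32)cc1 | intermediate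
24 | 13-(dimethylamino)-11,13-dihydro derivative of 26 (C11 epimers) | COc1ccc(CO[C@H]2C/C(C)=C/[C@H]3O[C@H]3C(=C)[C@@H](O[Si](C)(C)C(C)(C)C)[C@H]3OC(=O)C(CN(C)C)[C@@H]32)cc1 | intermediate (not isolated)
25 | 13-(trimethylammonio) iodide of 24 | COc1ccc(CO[C@H]2C/C(C)=C/[C@H]3O[C@H]3C(=C)[C@@H](O[Si](C)(C)C(C)(C)C)[C@H]3OC(=O)C(C[N+](C)(C)C)[C@@H]32)cc1.[I-] | intermediate (not isolated)
26 | (1(10)E,2R,3S,5R,6S,7R,8S)-5-[(tert-butyldimethylsilyl)oxy]-2,3-epoxy-8-[(4-methoxybenzyl)oxy]germacra-1(10),4(15),11(13)-trien-12,6-olide | COc1ccc(CO[C@H]2C/C(C)=C/[C@H]3O[C@H]3C(=C)[C@@H](O[Si](C)(C)C(C)(C)C)[C@H]3OC(=O)C(=C)[C@@H]32)cc1 | intermediate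
27 | (1(10)E,2R,3S,5R,6S,7R,8S)-5-[(tert-butyldimethylsilyl)oxy]-2,3-epoxy-8-hydroxygermacra-1(10),4(15),11(13)-trien-12,6-olide | O[C@H]1C/C(C)=C/[C@H]2O[C@H]2C(=C)[C@@H](O[Si](C)(C)C(C)(C)C)[C@H]2OC(=O)C(=C)[C@@H]21 | intermediate
28 | (1(10)E,2R,3S,5R,6S,7R,8S)-5-[(tert-butyldimethylsilyl)oxy]-2,3-epoxy-8-(methacryloyloxy)germacra-1(10),4(15),11(13)-trien-12,6-olide | C=C(C)C(=O)O[C@H]1C/C(C)=C/[C@H]2O[C@H]2C(=C)[C@@H](O[Si](C)(C)C(C)(C)C)[C@H]2OC(=O)C(=C)[C@@H]21 | intermediate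
29 | (1R,2S,3S,5R,6S,7R,8S,10R)-5-[(tert-butyldimethylsilyl)oxy]-1,10:2,3-diepoxy-8-(methacryloyloxy)germacra-4(15),11(13)-dien-12,6-olide | C=C(C)C(=O)O[C@H]1C[C@@]2(C)O[C@@H]2[C@H]2O[C@H]2C(=C)[C@@H](O[Si](C)(C)C(C)(C)C)[C@H]2OC(=O)C(=C)[C@@H]21 | intermediate
30 | (1R,2S,3S,5R,6S,7R,8S,10R)-1,10:2,3-diepoxy-5-hydroxy-8-(methacryloyloxy)germacra-4(15),11(13)-dien-12,6-olide (ACon1_002091) | C=C(C)C(=O)O[C@H]1C[C@@]2(C)O[C@@H]2[C@H]2O[C@H]2C(=C)[C@@H](O)[C@H]2OC(=O)C(=C)[C@@H]21 | target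

**Step count**

Total: 16 steps. Longest linear sequence: 14 steps (steps 1–6 and 9–16); steps 7–8 make the vinyl bromide used in step 9.

**Steps most likely to fail, with fallbacks**

Step 3 (ene reaction and oxygen transfer). The ene reaction may take a methyl hydrogen instead of H–C2, may touch the isopropenyl group, or the titanium step may give poor syn selectivity. The fallback sets out from 4 and builds the same array stepwise by directed reactions. VO(acac)2 with t-BuOOH epoxidises the C3=C4 bond syn to the C5 hydroxyl to give the 3,4-epoxy alcohol F1. Sodium phenylselenide (from (PhSe)2 and NaBH4 in EtOH) opens it at C3 to the hydroxy selenide F2. H2O2 oxidation and selenoxide syn elimination toward C2 give the allylic diol F3. A second VO(acac)2/t-BuOOH epoxidation, directed by the tertiary C4 hydroxyl, returns to the route at 6.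

Step 10 (oxy-Cope and alkylation). The β-alkoxy potassium enolate 20 can lose 4-methoxybenzyl oxide before it is alkylated, and the C7 face selectivity is not secured. The fallback sets out from 18 and avoids a free enolate at the rearrangement temperature. Silylation (Me3SiOTf, 2,6-lutidine) gives the trimethylsilyl ether F4. Neutral thermal siloxy-Cope rearrangement (o-dichlorobenzene, 180 °C) gives the ring-expanded trimethylsilyl enol ether F5 through the same chair. MeLi at −78 °C then releases the lithium enolate, which is alkylated cold with methyl bromoacetate to rejoin the route at 21.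

Step 11 (ketone reduction). The C6 ketone is flanked by groups on opposite faces, so hydride may arrive from the wrong side. The fallback sets out from 21. If reduction gives mainly the C6 epimer, which closes to the cis-fused 6-epi-lactone F6, LiOH opens it to the 6-epi hydroxy acid F7. Mitsunobu lactonisation (PPh3, diisopropyl azodicarboxylate) then closes the ring with inversion at C6 and comes back to the route at 23.

**Further compounds**

F1 | step 3 | (1S,2S,3R,4R,6R)-1-methyl-4-(prop-1-en-2-yl)-3-[(triethylsilyl)oxy]-7-oxabicyclo[4.1.0]heptan-2-ol | C[C@@]12O[C@@H]1C[C@H](C(C)=C)[C@@H](O[Si](CC)(CC)CC)[C@@H]2O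
F2 | step 3 | (1S,2S,3S,5R,6R)-2-methyl-3-(phenylselanyl)-5-(prop-1-en-2-yl)-6-[(triethylsilyl)oxy]cyclohexane-1,2-diol | C[C@@]1(O)[C@@H]([Se]c2ccccc2)C[C@H](C(C)=C)[C@@H](O[Si](CC)(CC)CC)[C@@H]1O
F3 | step 3 | (1S,2R,5R,6R)-2-methyl-5-(prop-1-en-2-yl)-6-[(triethylsilyl)oxy]cyclohex-3-ene-1,2-diol | C[C@@]1(O)C=C[C@H](C(C)=C)[C@@H](O[Si](CC)(CC)CC)[C@@H]1O
F4 | step 10 | trimethylsilyl ether of 18 | C=C1[C@@H]2O[C@@H]2[C@H](C(C)=C)[C@@](O[Si](C)(C)C)(/C=C\OCc3ccc(OC)cc3)[C@@H]1O[Si](C)(C)C(C)(C)C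
F5 | step 10 | C6 trimethylsilyl enol ether (C6=C7) of the ring-expanded ketone | COc1ccc(CO[C@H]2C/C(C)=C/[C@H]3O[C@H]3C(=C)[C@@H](O[Si](C)(C)C(C)(C)C)C(O[Si](C)(C)C)=C2)cc1
F6 | step 11 | (1(10)E,2R,3S,5R,6R,7R,8S)-5-[(tert-butyldimethylsilyl)oxy]-2,3-epoxy-8-[(4-methoxybenzyl)oxy]-13-norgermacra-1(10),4(15)-dien-12,6-olide (cis-fused) | COc1ccc(CO[C@H]2C/C(C)=C/[C@H]3O[C@H]3C(=C)[C@@H](O[Si](C)(C)C(C)(C)C)[C@@H]3OC(=O)C[C@@H]32)cc1
F7 | step 11 | (1(10)E,2R,3S,5R,6R,7S,8S)-5-[(tert-butyldimethylsilyl)oxy]-2,3-epoxy-6-hydroxy-8-[(4-methoxybenzyl)oxy]-13-norgermacra-1(10),4(15)-dien-12-oic acid | COc1ccc(CO[C@H]2C/C(C)=C/[C@H]3O[C@H]3C(=C)[C@@H](O[Si](C)(C)C(C)(C)C)[C@H](O)[C@@H]2CC(=O)O)cc1
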